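**Plan**

1. The target is an achiral tridepside: ring A (terminal 2,4-dihydroxy-6-methylbenzoyl, locants C1''–C6''), ring B (central, primed locants) and ring C (the 2-methoxy-6-methylbenzoic acid).
2. The retrosynthesis cuts ring A itself at C2''–C3'', C4''–C5'' and C1''–C2'', then the acrylic ester bond at O4' of ring B, then the depside ester between rings B and C.
3. Enabling feature: ring A is a resorcinol whose C2''–OH maps onto a ketene carbonyl and whose C4''–O maps onto the oxygen of a siloxyalkyne; C5'', C6'' (with its CH3) and C1'' (with the ester carbonyl) come from C5, C3 and C2 of an (E)-5-diazo-3-methyl-4-oxopent-2-enoate.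
4. Forward: orsellinic acid gives the ring C phenol and the ring B acid through one shared allyl ether, and these are joined to the B–C didepside phenol. 2,3-Butanedione gives the diazo enoic acid, which is esterified with that phenol; ring A is built last by benzannulation, and two deprotections finish.
5. Stereochemistry: the target has no stereocentre; the only geometric element is the E alkene of the annulation precursor, set by the Wittig step and consumed on aromatisation.

Key step: step 15

Remark: the diazoketone is made by diazo transfer to a methyl ketone rather than from an acid chloride and diazomethane, because the fumarate-type alkene would compete as a dipolarophile for diazomethane.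
Remark: the parent siloxyalkyne 23 is assumed to be non-commercial and is prepared in step 14.

**Route**

Step 1
Reactants: 1 orsellinic acid (2,4-dihydroxy-6-methylbenzoic acid)
Product: 2 benzyl 2,4-dihydroxy-6-methylbenzoate
Conditions: BnBr (1.05 equiv), KHCO3, DMF, 40 °C
Reagents that add atoms: benzyl bromide, BrCc1ccccc1
Why: Carboxylate O-alkylation (SN2); hydrogencarbonate deprotonates only the carboxylic acid, so both phenols should stay free.

Step 2
Reactants: 2 benzyl 2,4-dihydroxy-6-methylbenzoate
Product: 3 benzyl 4-(allyloxy)-2-hydroxy-6-methylbenzoate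
Conditions: allyl bromide (1.1 equiv), K2CO3, acetone, reflux
Reagents that add atoms: allyl bromide, C=CCBr
Why: Williamson etherification; the C2 hydroxyl is hydrogen-bonded to the ester carbonyl and far less nucleophilic, so one equivalent of allyl bromide should alkylate the C4 hydroxyl only.

Step 3
Reactants: 3 benzyl 4-(allyloxy)-2-hydroxy-6-methylbenzoate
Product: 4 benzyl 4-(allyloxy)-2-methoxy-6-methylbenzoate
Conditions: MeI (excess), K2CO3, DMF, 50 °C
Reagents that add atoms: iodomethane, CI
Why: Williamson methylation of the remaining chelated phenol under more forcing conditions; benzyl ester and allyl ether are inert.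

Step 4
Reactants: 4 benzyl 4-(allyloxy)-2-methoxy-6-methylbenzoate
Product: 5 benzyl 4-hydroxy-2-methoxy-6-methylbenzoate
Conditions: Pd(PPh3)4 (cat.), morpholine, THF, rt
Reagents that add atoms: none
Why: Tsuji–Trost deallylation: zerovalent palladium ionises the allyl aryl ether and morpholine captures the allyl fragment, leaving benzyl ester and methyl ether untouched.

Step 5
Reactants: 3 benzyl 4-(allyloxy)-2-hydroxy-6-methylbenzoate
Product: 6 benzyl 4-(allyloxy)-2-(benzyloxy)-6-methylbenzoate
Conditions: BnBr, K2CO3, DMF, 60 °C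
Reagents that add atoms: benzyl bromide, BrCc1ccccc1
Why: Williamson benzylation of the chelated C2 hydroxyl, giving a ring B unit whose two phenolic oxygens carry orthogonal groups.

Step 6
Reactants: 6 benzyl 4-(allyloxy)-2-(benzyloxy)-6-methylbenzoate
Product: 7 4-(allyloxy)-2-(benzyloxy)-6-methylbenzoic acid
Conditions: KOH, MeOH/H2O/1,4-dioxane, reflux; then aq. HCl
Reagents that add atoms: potassium hydroxide, [K+].[OH-]
Why: Saponification of the di-ortho-substituted benzoate needs hot aqueous alkali, to which the allyl and benzyl aryl ethers are stable; acidification gives the free acid.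

Step 7
Reactants: 7 4-(allyloxy)-2-(benzyloxy)-6-methylbenzoic acid, 5 benzyl 4-hydroxy-2-methoxy-6-methylbenzoate
Product: 9 benzyl 4-{[4-(allyloxy)-2-(benzyloxy)-6-methylbenzoyl]oxy}-2-methoxy-6-methylbenzoate, via mixed anhydride 8 (not isolated)
Conditions: (CF3CO)2O (excess), toluene, rt
Reagents that add atoms: none
Why: Depside esterification through mixed anhydride 8: trifluoroacetic anhydride activates the hindered, electron-rich acid strongly enough for the free C4 phenol of 5 to be acylated at room temperature, and the allyl, benzyl and methyl ethers tolerate the trifluoroacetic acid formed.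

Step 8
Reactants: 9 benzyl 4-{[4-(allyloxy)-2-(benzyloxy)-6-methylbenzoyl]oxy}-2-methoxy-6-methylbenzoate
Product: 10 benzyl 4-{[2-(benzyloxy)-4-hydroxy-6-methylbenzoyl]oxy}-2-methoxy-6-methylbenzoate
Conditions: Pd(PPh3)4 (cat.), morpholine, THF, rt
Reagents that add atoms: none
Why: Tsuji–Trost deallylation as in step 4; the hindered depside ester and the benzyl groups should not be touched by morpholine or zerovalent palladium.

Step 9
Reactants: 11 2,3-butanedione, 12 ethyl (triphenylphosphoranylidene)acetate
Product: 13 ethyl (2E)-3-methyl-4-oxopent-2-enoate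
Conditions: 11 (excess), CH2Cl2, 0 °C to rt
Reagents that add atoms: none
Why: Wittig olefination of one carbonyl of the diketone by the stabilised ylide; thermodynamic control places the ester trans to the acetyl group (E), and excess diketone suppresses double olefination.

Step 10
Reactants: 13 ethyl (2E)-3-methyl-4-oxopent-2-enoate
Product: 15 ethyl (2E)-7,7,7-trifluoro-3-methyl-4,6-dioxohept-2-enoate, via lithium enolate 14 (not isolated)
Conditions: LiN(SiMe3)2, THF, −78 °C; then CF3CO2CH2CF3; aq. HCl work-up, used crude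
Reagents that add atoms: 2,2,2-trifluoroethyl trifluoroacetate, O=C(OCC(F)(F)F)C(F)(F)F
Why: Kinetic deprotonation of the acetyl methyl group by the hindered amide and Claisen-type C-acylation of enolate 14 by the activated trifluoroacetate give the 1,3-diketone needed for diazo transfer; the ester has no alpha hydrogen.

Step 11
Reactants: 15 ethyl (2E)-7,7,7-trifluoro-3-methyl-4,6-dioxohept-2-enoate
Product: 16 ethyl (2E)-5-diazo-3-methyl-4-oxopent-2-enoate
Conditions: MeSO2N3, Et3N, H2O (1 equiv), MeCN, rt
Reagents that add atoms: methanesulfonyl azide, CS(=O)(=O)N=[N+]=[N-]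
Why: Deacylative (Regitz-type) diazo transfer: the diketone anion attacks the sulfonyl azide and the trifluoroacetyl group is cleaved in the same operation, giving the alpha'-diazo enone without exposing the electron-poor alkene to diazomethane.

Step 12
Reactants: 16 ethyl (2E)-5-diazo-3-methyl-4-oxopent-2-enoate
Product: 17 (2E)-5-diazo-3-methyl-4-oxopent-2-enoic acid
Conditions: LiOH, THF/H2O, 0 °C; then cold aq. H3PO4 to pH 3, rapid extraction
Reagents that add atoms: lithium hydroxide, [Li+].[OH-]
Why: Saponification of the ethyl ester at 0 °C; alpha-diazoketones are stable to aqueous base and to brief contact with a weak acid, so careful cold acidification should release the acid intact.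

Step 13
Reactants: 17 (2E)-5-diazo-3-methyl-4-oxopent-2-enoic acid, 10 benzyl 4-{[2-(benzyloxy)-4-hydroxy-6-methylbenzoyl]oxy}-2-methoxy-6-methylbenzoate
Product: 18 3-(benzyloxy)-4-{[4-(benzyloxycarbonyl)-3-methoxy-5-methylphenoxy]carbonyl}-5-methylphenyl (2E)-5-diazo-3-methyl-4-oxopent-2-enoate
Conditions: DCC, DMAP (cat.), CH2Cl2, 0 °C to rt, in the dark
Reagents that add atoms: none
Why: Steglich esterification: carbodiimide activation and acyl transfer by DMAP under neutral conditions join the unhindered acrylic carboxyl to the unhindered C4' phenol of ring B without harming the diazoketone.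

Step 14
Reactants: 19 acetylene, 20 triisopropylsilyl trifluoromethanesulfonate
Product: 23 (triisopropylsilyloxy)acetylene, via lithium acetylide 21 (not isolated), via lithium ethynolate 22 (not isolated)
Conditions: 19 (excess), n-BuLi, THF, −78 °C; LiOO-t-Bu (from t-BuOOH and LiN(SiMe3)2, THF, −78 °C), −78 to −10 °C; i-Pr3SiOTf, −78 to 0 °C; pentane/aq. NaHCO3, distillation
Reagents that add atoms: tert-butyl hydroperoxide, CC(C)(C)OO
Why: Lithium tert-butyl peroxide transfers electrophilic oxygen to acetylide 21 to give ynolate 22, and the bulky silyl triflate then reacts at oxygen rather than carbon to give the silyl ynol ether (acetylide oxidation followed by ynolate O-silylation).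

Step 15
Reactants: 18 3-(benzyloxy)-4-{[4-(benzyloxycarbonyl)-3-methoxy-5-methylphenoxy]carbonyl}-5-methylphenyl (2E)-5-diazo-3-methyl-4-oxopent-2-enoate, 23 (triisopropylsilyloxy)acetylene
Product: 28 benzyl 4-{[2-(benzyloxy)-4-{[2-hydroxy-6-methyl-4-(triisopropylsilyloxy)benzoyl]oxy}-6-methylbenzoyl]oxy}-2-methoxy-6-methylbenzoate, via vinylketene 24 (not isolated), via 4-vinylcyclobutenone 25 (not isolated), via dienylketene 26 (not isolated), via cyclohexadienone 27 (not isolated)
Conditions: 23 (3 equiv), hν (365 nm LED), degassed ClCH2CH2Cl, rt; then 80 °C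
Reagents that add atoms: none
Why: Long-wavelength irradiation expels N2 from 18 and the alkenyl group shifts to the carbene carbon (photochemical Wolff rearrangement) to give the (E)-vinylketene 24; the nucleophilic CH terminus of 23 then adds to the ketene carbonyl carbon and the siloxy-bearing carbon to the ketene alpha carbon in a (2+2) cycloaddition (C2''–C3'' and C4''–C5'' bonds), giving 4-vinylcyclobutenone 25. Reversible 4π conrotatory opening of 25 gives dienylketene 26, whose 6π disrotatory electrocyclisation forms C1''–C2'' and closes ring A as cyclohexadienone 27, which enolises to phenol 28. The closest known reaction type is the Danheiser benzannulation in its photochemical Wolff variant with siloxyalkynes, applied here to a vinylketene that carries an aryl ester at its terminus. No stereocentre is created; the stereocentres of 25 and 27 are transient and vanish on aromatisation. The selectivity needed is regiochemical (ketene oxygen to C2'', alkyne oxygen to C4'') and is secured by the polarisation of the ynol ether, while the E alkene keeps the ester away from the ketene, so the ketene cannot close onto the ester carbonyl and hydrogen, not the ester, points inward in the 6π closure. Light of 365 nm should excite only the diazoketone and spare the aryl esters from photo-Fries migration, and the excess of 23 should outrun acylation of the product phenol by the ketene.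

Step 16
Reactants: 28 benzyl 4-{[2-(benzyloxy)-4-{[2-hydroxy-6-methyl-4-(triisopropylsilyloxy)benzoyl]oxy}-6-methylbenzoyl]oxy}-2-methoxy-6-methylbenzoate
Product: 29 benzyl 4-{[2-(benzyloxy)-4-[(2,4-dihydroxy-6-methylbenzoyl)oxy]-6-methylbenzoyl]oxy}-2-methoxy-6-methylbenzoate
Conditions: Bu4NF, AcOH, THF, 0 °C
Reagents that add atoms: none
Why: Fluoride cleaves the aryl silyl ether; buffering with acetic acid keeps the liberated phenoxide from attacking the depside esters.

Step 17
Reactants: 29 benzyl 4-{[2-(benzyloxy)-4-[(2,4-dihydroxy-6-methylbenzoyl)oxy]-6-methylbenzoyl]oxy}-2-methoxy-6-methylbenzoate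
Product: 30 4-{[4-[(2,4-dihydroxy-6-methylbenzoyl)oxy]-2-hydroxy-6-methylbenzoyl]oxy}-2-methoxy-6-methylbenzoic acid (CNP0283563.0)
Conditions: H2 (1 atm), Pd/C, EtOAc/THF, rt
Reagents that add atoms: none
Why: Hydrogenolysis over palladium removes the benzyl ether of ring B and the benzyl ester of ring C in one operation, while the aryl esters, the methyl ether and the arenes are inert.

**Compound list**

1 | orsellinic acid (2,4-dihydroxy-6-methylbenzoic acid) | Cc1cc(O)cc(O)c1C(=O)O | starting material
2 | benzyl 2,4-dihydroxy-6-methylbenzoate | Cc1cc(O)cc(O)c1C(=O)OCc1ccccc1 | intermediate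
3 | benzyl 4-(allyloxy)-2-hydroxy-6-methylbenzoate | C=CCOc1cc(C)c(C(=O)OCc2ccccc2)c(O)c1 | intermediate
4 | benzyl 4-(allyloxy)-2-methoxy-6-methylbenzoate | C=CCOc1cc(C)c(C(=O)OCc2ccccc2)c(OC)c1 | intermediate
5 | benzyl 4-hydroxy-2-methoxy-6-methylbenzoate (ring C phenol) | COc1cc(O)cc(C)c1C(=O)OCc1ccccc1 | intermediate
6 | benzyl 4-(allyloxy)-2-(benzyloxy)-6-methylbenzoate | C=CCOc1cc(C)c(C(=O)OCc2ccccc2)c(OCc2ccccc2)c1 | intermediate
7 | 4-(allyloxy)-2-(benzyloxy)-6-methylbenzoic acid (ring B acid) | C=CCOc1cc(C)c(C(=O)O)c(OCc2ccccc2)c1 | intermediate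
8 | 4-(allyloxy)-2-(benzyloxy)-6-methylbenzoic trifluoroacetic anhydride (mixed anhydride) | C=CCOc1cc(C)c(C(=O)OC(=O)C(F)(F)F)c(OCc2ccccc2)c1 | intermediate
9 | benzyl 4-{[4-(allyloxy)-2-(benzyloxy)-6-methylbenzoyl]oxy}-2-methoxy-6-methylbenzoate | C=CCOc1cc(C)c(C(=O)Oc2cc(C)c(C(=O)OCc3ccccc3)c(OC)c2)c(OCc2ccccc2)c1 | intermediate
10 | benzyl 4-{[2-(benzyloxy)-4-hydroxy-6-methylbenzoyl]oxy}-2-methoxy-6-methylbenzoate (B–C didepside phenol) | Oc1cc(C)c(C(=O)Oc2cc(C)c(C(=O)OCc3ccccc3)c(OC)c2)c(OCc2ccccc2)c1 | intermediate
11 | 2,3-butanedione | CC(=O)C(C)=O | starting material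
12 | ethyl (triphenylphosphoranylidene)acetate | CCOC(=O)C=P(c1ccccc1)(c1ccccc1)c1ccccc1 | starting material
13 | ethyl (2E)-3-methyl-4-oxopent-2-enoate | CC(=O)/C(C)=C/C(=O)OCC | intermediate
14 | lithium enolate of 13 (lithium (3E)-5-ethoxy-3-methyl-5-oxopenta-1,3-dien-2-olate) | [Li+].[O-]C(=C)/C(C)=C/C(=O)OCC | intermediate
15 | ethyl (2E)-7,7,7-trifluoro-3-methyl-4,6-dioxohept-2-enoate | O=C(CC(=O)/C(C)=C/C(=O)OCC)C(F)(F)F | intermediate
16 | ethyl (2E)-5-diazo-3-methyl-4-oxopent-2-enoate | [N-]=[N+]=CC(=O)/C(C)=C/C(=O)OCC | intermediate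
17 | (2E)-5-diazo-3-methyl-4-oxopent-2-enoic acid | [N-]=[N+]=CC(=O)/C(C)=C/C(=O)O | intermediate
18 | 3-(benzyloxy)-4-{[4-(benzyloxycarbonyl)-3-methoxy-5-methylphenoxy]carbonyl}-5-methylphenyl (2E)-5-diazo-3-methyl-4-oxopent-2-enoate (the O4' ester of 10) | [N-]=[N+]=CC(=O)/C(C)=C/C(=O)Oc1cc(C)c(C(=O)Oc2cc(C)c(C(=O)OCc3ccccc3)c(OC)c2)c(OCc2ccccc2)c1 | intermediate
19 | acetylene | C#C | starting material
20 | triisopropylsilyl trifluoromethanesulfonate | CC(C)[Si](OS(=O)(=O)C(F)(F)F)(C(C)C)C(C)C | starting material
21 | lithium acetylide | [Li+].[C-]#C | intermediate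
22 | lithium ethynolate | [Li+].[O-]C#C | intermediate
23 | (triisopropylsilyloxy)acetylene | C#CO[Si](C(C)C)(C(C)C)C(C)C | intermediate
24 | vinylketene: (2E)-3-methyl-5-oxopenta-2,4-dienoate of phenol 10 | O=C=C/C(C)=C/C(=O)Oc1cc(C)c(C(=O)Oc2cc(C)c(C(=O)OCc3ccccc3)c(OC)c2)c(OCc2ccccc2)c1 | intermediate
25 | 4-vinylcyclobutenone: (2E)-3-[4-oxo-2-(triisopropylsilyloxy)cyclobut-2-en-1-yl]but-2-enoate of phenol 10 (racemic at the ring carbon) | O=C1C=C(O[Si](C(C)C)(C(C)C)C(C)C)C1/C(C)=C/C(=O)Oc1cc(C)c(C(=O)Oc2cc(C)c(C(=O)OCc3ccccc3)c(OC)c2)c(OCc2ccccc2)c1 | intermediate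
26 | dienylketene: (2E,4E)-3-methyl-7-oxo-5-(triisopropylsilyloxy)hepta-2,4,6-trienoate of phenol 10 (C3 and C6 cis across C4=C5) | O=C=C/C(O[Si](C(C)C)(C(C)C)C(C)C)=C\C(C)=C\C(=O)Oc1cc(C)c(C(=O)Oc2cc(C)c(C(=O)OCc3ccccc3)c(OC)c2)c(OCc2ccccc2)c1 | intermediate
27 | cyclohexadienone: 2-methyl-6-oxo-4-(triisopropylsilyloxy)cyclohexa-2,4-diene-1-carboxylate of phenol 10 (racemic) | O=C1C=C(O[Si](C(C)C)(C(C)C)C(C)C)C=C(C)C1C(=O)Oc1cc(C)c(C(=O)Oc2cc(C)c(C(=O)OCc3ccccc3)c(OC)c2)c(OCc2ccccc2)c1 | intermediate
28 | benzyl 4-{[2-(benzyloxy)-4-{[2-hydroxy-6-methyl-4-(triisopropylsilyloxy)benzoyl]oxy}-6-methylbenzoyl]oxy}-2-methoxy-6-methylbenzoate | Cc1cc(O[Si](C(C)C)(C(C)C)C(C)C)cc(O)c1C(=O)Oc1cc(C)c(C(=O)Oc2cc(C)c(C(=O)OCc3ccccc3)c(OC)c2)c(OCc2ccccc2)c1 | intermediate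
29 | benzyl 4-{[2-(benzyloxy)-4-[(2,4-dihydroxy-6-methylbenzoyl)oxy]-6-methylbenzoyl]oxy}-2-methoxy-6-methylbenzoate | Cc1cc(O)cc(O)c1C(=O)Oc1cc(C)c(C(=O)Oc2cc(C)c(C(=O)OCc3ccccc3)c(OC)c2)c(OCc2ccccc2)c1 | intermediate
30 | 4-{[4-[(2,4-dihydroxy-6-methylbenzoyl)oxy]-2-hydroxy-6-methylbenzoyl]oxy}-2-methoxy-6-methylbenzoic acid (CNP0283563.0) | COc1cc(OC(=O)c2c(C)cc(OC(=O)c3c(C)cc(O)cc3O)cc2O)cc(C)c1C(=O)O | target

**Step count and risks**

Total step count: 17.
Longest linear sequence: 10 steps (steps 1, 2, 5, 6, 7, 8, 13, 15, 16, 17).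

Steps most likely to fail:

1. Step 15 (benzannulation).
 - What may go wrong: light absorbed by the aryl esters would start photo-Fries acyl migration in the depside. Photoisomerisation of the E diazo enone to its Z isomer would bring the ester next to the ketene, which then closes onto the ester carbonyl. The chelated phenol being formed may be acylated by ketene that has not yet met the alkyne. The thermal opening of the cyclobutenone may stall.
 - Fallback: ring A is attached ready-made by the classical depside esterification. Setting out from 1, exhaustive benzylation (BnBr, K2CO3, DMF) would give benzyl 2,4-bis(benzyloxy)-6-methylbenzoate F1. Saponification (KOH, MeOH/H2O/1,4-dioxane, reflux) would give 2,4-bis(benzyloxy)-6-methylbenzoic acid F2. Esterification of F2 with phenol 10 under (CF3CO)2O in toluene would give the fully benzylated tridepside F3. Hydrogenolysis of F3 (H2, Pd/C) comes back to the route at the target 30.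

2. Step 14 (siloxyalkyne).
 - What may go wrong: mono-lithium acetylide disproportionates to insoluble dilithium acetylide while the mixture is warmed for oxygen transfer. Silylation may occur at carbon and lead to the silylketene. The volatile product may be lost on concentration or hydrolysed during purification.
 - Fallback: a carbon-blocked alkyne whose acetylide is stable at 0 °C is used, and the blocking group is removed after the annulation. (Trimethylsilyl)acetylene would be taken through the same deprotonation, peroxide oxygenation and silylation with 20 to give 1-(triisopropylsilyloxy)-2-(trimethylsilyl)acetylene F4. Benzannulation of F4 with 18 under the conditions of step 15 would give the C3''-trimethylsilyl analogue of 28, F5. Ipso-protodesilylation at C3'', which is activated by both flanking oxygens (CF3CO2H, CH2Cl2, 0 °C), comes back to the route at 28.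

3. Step 12 (ester cleavage beside the diazo enone).
 - What may go wrong: hydroxide adds in conjugate fashion to the doubly activated alkene, the diazo enone oligomerises in base, or nitrogen is lost during acidification.
 - Fallback: the ester is cleaved before the diazo group exists, and the diazo transfer is moved behind the esterification. Setting out from 13, acid hydrolysis (aq. HCl, 1,4-dioxane, 80 °C) would give (2E)-3-methyl-4-oxopent-2-enoic acid F6. Steglich esterification of F6 with 10 (DCC, DMAP, CH2Cl2) would give the aryl keto ester F7. Trifluoroacetylation as in step 10 (LiN(SiMe3)2, THF, −78 °C, then CF3CO2CH2CF3; aryl esters tolerate the hindered amide at this temperature) would give diketone F8. Diazo transfer as in step 11 comes back to the route at 18.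

Further compounds
F1 | step 15 | benzyl 2,4-bis(benzyloxy)-6-methylbenzoate | Cc1cc(OCc2ccccc2)cc(OCc2ccccc2)c1C(=O)OCc1ccccc1
F2 | step 15 | 2,4-bis(benzyloxy)-6-methylbenzoic acid | Cc1cc(OCc2ccccc2)cc(OCc2ccccc2)c1C(=O)O
F3 | step 15 | benzyl 4-{[2-(benzyloxy)-4-{[2,4-bis(benzyloxy)-6-methylbenzoyl]oxy}-6-methylbenzoyl]oxy}-2-methoxy-6-methylbenzoate | Cc1cc(OCc2ccccc2)cc(OCc2ccccc2)c1C(=O)Oc1cc(C)c(C(=O)Oc2cc(C)c(C(=O)OCc3ccccc3)c(OC)c2)c(OCc2ccccc2)c1
F4 | step 14 | 1-(triisopropylsilyloxy)-2-(trimethylsilyl)acetylene | C[Si](C)(C)C#CO[Si](C(C)C)(C(C)C)C(C)C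
F5 | step 14 | benzyl 4-{[2-(benzyloxy)-4-{[2-hydroxy-6-methyl-4-(triisopropylsilyloxy)-3-(trimethylsilyl)benzoyl]oxy}-6-methylbenzoyl]oxy}-2-methoxy-6-methylbenzoate | Cc1cc(O[Si](C(C)C)(C(C)C)C(C)C)c([Si](C)(C)C)c(O)c1C(=O)Oc1cc(C)c(C(=O)Oc2cc(C)c(C(=O)OCc3ccccc3)c(OC)c2)c(OCc2ccccc2)c1
F6 | step 12 | (2E)-3-methyl-4-oxopent-2-enoic acid | CC(=O)/C(C)=C/C(=O)O
F7 | step 12 | 3-(benzyloxy)-4-{[4-(benzyloxycarbonyl)-3-methoxy-5-methylphenoxy]carbonyl}-5-methylphenyl (2E)-3-methyl-4-oxopent-2-enoate | CC(=O)/C(C)=C/C(=O)Oc1cc(C)c(C(=O)Oc2cc(C)c(C(=O)OCc3ccccc3)c(OC)c2)c(OCc2ccccc2)c1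
F8 | step 12 | 3-(benzyloxy)-4-{[4-(benzyloxycarbonyl)-3-methoxy-5-methylphenoxy]carbonyl}-5-methylphenyl (2E)-7,7,7-trifluoro-3-methyl-4,6-dioxohept-2-enoate | O=C(CC(=O)/C(C)=C/C(=O)Oc1cc(C)c(C(=O)Oc2cc(C)c(C(=O)OCc3ccccc3)c(OC)c2)c(OCc2ccccc2)c1)C(F)(F)F
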